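If we keep a ledger of the substrate, the limiting reagent at 0.10 M against 0.130 M of coupling partner, with an open column for whatever is not yet target or side product, each mole that leaves that column is booked to target or to side product, and both entries draw on the same intermediate, so by the steps on the card the ratio of their rates contains neither the amount of intermediate nor the free catalyst, which works one step earlier.

| setting | cedar | birch | alder | gamma | epsilon | delta | theta |
|---|---|---|---|---|---|---|---|
| substrate | 0.10 M | 0.10 M | 0.10 M | 0.10 M | 0.10 M (fed, over 1.0 h) | 0.10 M | 0.10 M |
| coupling partner | 0.13 M | 0.13 M | 0.13 M | 0.130 M (fed, over 1.0 h) | 0.130 M | 0.130 M (in portions, 5, over 1.0 h) | 0.130 M |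
| free catalyst | 2 mM | 1.3 mM | 3 mM | 2.0 mM | 2.0 mM | 2.0 mM | 2.0 mM |
| second catalyst | 0.50 mM | 0.50 mM | 0.50 mM | 0.50 mM | 0.50 mM | 0.50 mM | 0.50 mM |
| remark | run made earlier | run made earlier | run made earlier | all else is in the flask from the start; the feed brings no volume worth counting | all else is in the flask from the start; the feed brings no volume worth counting | first portion at the start, last at 1.0 h | everything together at the start |
| time |  |  |  | 80 min | 80 min | 80 min | 80 min |

| run | time / min | target / % | side product / % |
|---|---|---|---|
| cedar | 6.00 | 0.5 | 0.4 |
| cedar | 10.0 | 0.7 | 0.8 |
| cedar | 15.0 | 2.0 | 1.0 |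
| cedar | 25.0 | 4.3 | 3.2 |
| cedar | 30.0 | 6.4 | 3.8 |
| cedar | 50.0 | 12.4 | 9.1 |
| cedar | 80.0 | 20.0 | 16.7 |
| birch | 8.00 | 0.6 | 0.5 |
| birch | 12.0 | 1.2 | 0.6 |
| birch | 20.0 | 2.5 | 0.5 |
| birch | 25.0 | 3.1 | 1.8 |
| birch | 40.0 | 6.9 | 4.0 |
| birch | 60.0 | 12.4 | 8.2 |
| birch | 90.0 | 17.9 | 14.7 |
| alder | 15.0 | 2.8 | 1.5 |
| alder | 30.0 | 8.6 | 6.3 |
| alder | 40.0 | 12.0 | 8.3 |
| alder | 60.0 | 18.4 | 14.8 |
| alder | 80.0 | 23.9 | 21.2 |
| alder | 90.0 | 25.5 | 24.3 |

(standard deviation of a reading: 0.3 percentage points)

- which flask leads in share of target in target plus side product ("all alike" within 1.5 percentage points) (gamma / epsilon / delta / theta / all alike)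
- share of target in target plus side product at the end, gamma
- share of target in target plus side product at the end, epsilon
- share of target in target plus side product at the end, delta
- share of target in target plus side product at the end, theta

- in percentages every species weighs as the substrate in it: one idle adduct counts as two
- for target the idle adduct and idle complex are counted in
- steps thought possible: substrate + free catalyst -> free catalyst + intermediate; coupling partner + second catalyst + intermediate -> second catalyst + target; intermediate -> side product; substrate + target <-> idle adduct; second catalyst + target <-> idle complex
- in an amount of target, one idle adduct counts as one target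

Cedar's books at 80.0 min show 20.0% in target and 16.7% in side product, with 63.3% still open, and the readings roughly bear the ratio out, since cedar at 50.0 min, birch at 60.0 min and alder at 40.0 min hold 12.4%, 12.4% and 12.0% of target beside 9.1%, 8.2% and 8.3% of side product. The same readings give a clock: the logarithm of alder's free catalyst over birch's, divided by the logarithm of birch's time over alder's, is 2.06, so at equal target free catalyst counts roughly as time squared. Epsilon's substrate arrives evenly over 1.0 h, so that a mole of it comes in on average half way through the feed, and its 80 min count as about 50.0 min at full charge, and this, minutes of full charge scaled by the square root of free catalyst over cedar's, we call the cedar time.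

Theta repeats cedar, so we take for it the share of cedar's last reading, 54.5%, and read at its cedar time on cedar, epsilon should book 12.4% and 9.1%, a share of 57.7%, which is higher than theta's. Gamma has received on average half of its partner charge during the feed and delta receives it in 5 portions, and partner is a factor of the coupling step but not of the side step, so we place both below theta.

The forecast led with epsilon at 57%, beside 54.5% for theta, 44.5% for gamma and 46.5% for delta, holding that “Epsilon keeps partner high and target low”. The flask gives 58.8% for epsilon, 54.7% for theta, 48.2% for gamma and 47.7% for delta.

    substrate + free catalyst → free catalyst + intermediate (k = 8.20 M⁻¹ min⁻¹)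
    coupling partner + second catalyst + intermediate → second catalyst + target (k = 220 M⁻² min⁻¹)
    intermediate → side product (k = 0.00750 min⁻¹)
    substrate + target ⇌ idle adduct, settled at all times (K = 3.40 M⁻¹)
    second catalyst + target ⇌ idle complex, settled at all times (K = 51.0 M⁻¹)

Epsilon holds 12.5% of target and 8.74% of side product at 80.0 min, close to what its cedar time read, and a further flask like epsilon with 0.0034 M of free catalyst has a cedar time of 65.2 min, where cedar's readings interpolate to 16.2% and 12.9% against its 16.2% and 12.4%. At 50.5 min in epsilon the coupling step gives intermediate a half-life of 60 min, while the side step alone gives 92 min in theta. The rate of the coupling step over that of the side step, in epsilon at that time, stands at 1.5.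

The data come from a simulation from invented constants.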